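## Structural features

The target is a daucane-type sesquiterpenoid: a cyclopentane (ring A, C1–C5) cis-fused along the C1–C5 bond to a cycloheptene (ring B, C1, C5, C6–C10) that holds the C8=C9 double bond. The numbering used throughout is C1 quaternary C–CH3, C2 CH–OH, C3 CH2, C4 C(OH)(isopropyl), C5 ring-fusion CH, C6 CH–O-angeloyl, C7 CH2, C8(CH3)=C9, C10 CH–O-angeloyl. With the C1 methyl defined as β, the groups 5-H, 2-OH, 4-isopropyl and 6-O-angeloyl are β and 4-OH and 10-O-angeloyl are α, which corresponds to (1R,2R,4S,5R,6R,10R). The six stereocentres are contiguous: the quaternary C1 is flanked by C2, C5 and C10, and C5 is flanked by C4 and C6, so the two oxygenated ring-B carbons sit on either side of the ring fusion. The fragile groups are the two (Z)-2-methylbut-2-enoates, which isomerise to tiglates under nucleophilic or basic catalysis and can migrate to free hydroxyls, the allylic C10 ester, and the C4 tertiary alcohol, which is β to C6 and invites retro-aldol cleavage or dehydration whenever C6 is a ketone. The real difficulty is the seven-membered ring with its cis fusion next to a quaternary carbon, together with the need to tell four oxygen functions apart. The key step exploits the fact that C6 and C10 are both oxygenated and 1,4-related through the C5–C1 bond: a C6–C10 bond turns ring B into a cyclobutane (C1–C5–C6–C10) carrying a cis-1,2-diol and fused to ring A and to a methylcyclopentane, which is the photoadduct of a cyclopentenone and a cyclic enediol bis-silyl ether.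

## Logic of the disconnections

20 ⇒ 19 ⇒ 16 + 17. The O–Si bond at C2 and the two ester C–O bonds at C6 and C10 are cut first. The angelates are the most fragile groups and should be exposed to as few operations as possible. The gain is 16, in which the two secondary hydroxyls differ from the tertiary C4 hydroxyl by hindrance alone and the C2 oxygen stays masked. The forward steps must acylate without Z-to-E isomerisation and desilylate without acyl migration.

16 ⇒ 15 ⇒ 14. The acetal C–O bonds at O4 and O6 are restored and the C10–H bond is cut, so the allylic carbinol becomes an enone. The enone is the natural precursor of an allylic alcohol and carries no stereocentre at C10. The demand is 1,2-reduction with hydride arriving on the β face.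

14 ⇒ 13 ⇒ 12. The C8=C9 double bond is removed by way of the C9=C10 silyl enol ether. This makes C8 tetrahedral, so its configuration becomes irrelevant, and reduces the problem to a saturated ketone. The demand is regiospecific enolisation, which the quaternary C1 guarantees, and dehydrogenation toward C8.

12 ⇒ 11 ⇒ 10. The acetal is opened and the C6–H bond is cut, so C6 becomes a ketone. The C4 hydroxyl stands β to C6 and can deliver hydride internally. The gain is a 6,10-dione. The forward step must reduce C6 and not C10, and from the face on which O4 lies.

10 ⇒ 9. A C6–C10 bond is added. The seven-membered ring is replaced by a four- and a five-membered ring, both easy to form, and the two ketones become a cis-1,2-diol. The forward step must cleave the glycol without touching the C4 tertiary alcohol, and the product is a labile β-hydroxy ketone.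

9 ⇒ 8 ⇒ 6 + 7. The two O–Si bonds are restored and the C4–isopropyl bond is cut. The addition must come before the diol is freed, because a free cyclobutanol β to a C4 ketone would fragment by retro-aldol. The demand is convex-face addition to an enolisable β-silyloxy ketone without elimination.

6 ⇒ 3 + 5. The cyclobutane bonds C1–C10 and C5–C6 are cut. The gain is two monocyclic five-membered components, one of them symmetric, so there is no regiochemical issue. The forward step must add on the enone face opposite the silyloxy group.

3 ⇒ 2 ⇒ 1, and 5 ⇒ 4. In 3 the C–CH3 bond at the β-carbon is cut and the enone is traced to its silyl enol ether and then to 1, which supplies the C2 stereocentre. In 5 the enediol C=C bond is cut back to the two ester carbons of 4. Both forward steps are standard; the first must avoid loss of the silyloxy group.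

## Other disconnections considered

Alternative 1: The C1–C5 bond is cut and a C1–C6 bond restored, which turns the hydroazulene into a decalin with a tertiary hydroxyl on C6 and a sulfonate on C5. In the forward step KOtBu would form the C6 alkoxide and C1 would migrate from C6 to C5 anti to the departing equatorial mesylate, giving A1, the cis-fused hydroazulen-6-one with C8=C9, the 10α ether and the 2β silyl ether in place.
- In its favour: the 1,2-shift is stereospecific, with retention at C1 and inversion at C5, and decalin stereocontrol is well understood.
- Better than the chosen plan: the C8=C9 alkene and the C10 stereocentre exist before the ring system is formed, so no late dehydrogenation or enone reduction is needed. It also needs no photochemistry, which helps on scale.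
- Against it: A1 has only a secondary silyl ether at C4, so the carbinol must still be made by oxidation and isopropyl addition with the C6 ketone present. A1 is a β,γ-unsaturated ketone with an acidic C5–H, so strong base threatens conjugation into C7=C8, loss of the C10 ether and epimerisation of the ring fusion. The C6 reduction would lack the C4 hydroxyl as director.
- Comparison: both plans reorganise easily made rings into the 5–7 system by a stereospecific two-electron process. The chosen one runs under neutral conditions and already carries the C4 carbinol. In step count the alternative saves about three late steps but spends more on assembling a five-stereocentre decalin and on C4, so it is expected to be longer overall.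

Alternative 2: The C4–C5 bond is cut. In the forward step Rh2(OAc)4 would decompose an α-diazo ester at C5 and the carbenoid would insert into the C4–H bond (a 1,5-insertion activated by the adjacent silyloxy oxygen), closing ring A with retention at C4 and giving A2, the cyclopentane cis-1,2-diester with the C4 tertiary silyl ether.
- Better than the chosen plan: the C4 centre is carried over stereospecifically from an acyclic secondary carbinol instead of resting on facial selectivity, and the step is catalytic and thermal.
- Equal to the chosen plan: ring A with its C1, C2 and C4 centres is delivered in defined form.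
- Against it: ring B is not addressed. C7–C9 must still be attached to the two ester carbons, the two methyl esters differentiated, the ring closed, and the C6 and C10 carbinol centres created on open chains with little inherent control. The acceptor carbenoid next to a quaternary ester-bearing carbon may undergo 1,2-shifts or insert into silyl ethyl groups, and the quaternary C1 must be set in an acyclic precursor.
- Comparison: the mechanism is cleaner for C4, but the chosen plan makes ring B and both of its oxygenated carbons in one cleavage, where the alternative would need eight or more further steps.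

Alternative 3: The C7–C8 and C1–C10 bonds are cut, dividing ring B into a four-carbon siloxydiene on ring A and a three-carbon vinylcarbenoid. In the forward step Rh2(S-DOSP)4 would cyclopropanate C6=C7 and the cis-divinylcyclopropane would undergo Cope rearrangement to give A3, the bicyclic cycloheptadiene with the C8 ester, the C5=C6 silyl enol ether and the 10α silyl ether.
- Better than the chosen plan: it is convergent, and it forms ring B, the quaternary C1 and the C10 centre in one operation with their relative configuration fixed by the boat-like Cope transition state. C8=C9 and the C6 oxygen are present from the start.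
- Against it: the Cope terminus C1 is a fully substituted alkene carbon, and the chiral diene may be mismatched with the chiral catalyst. A3 has no C4 hydroxyl, so a late hydroxylation of the C4–H bond with retention or an enone–epoxide detour is needed. The C8 ester must be reduced to a methyl group, and C5 and C6 must be set without the C4 hydroxyl as director.
- Comparison: both rely on stereospecific pericyclic or concerted steps. The alternative reaches the bicycle in fewer steps but needs more afterwards, so overall step economy is judged similar or worse.

Key step: step 7

Remark on the chemistry: the C8 methyl of compounds 6 and 8–13 is drawn as the epimer expected from approach of 3 to the face of 5 remote from its methyl group; the other C8 epimer would follow the same route and converge at 14, where C8 becomes trigonal.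

Step 1
Reactants: 1 (R)-4-(tert-butyldimethylsilyloxy)cyclopent-2-en-1-one
Product: 2 (3R,4R)-4-(tert-butyldimethylsilyloxy)-3-methyl-1-(trimethylsilyloxy)cyclopent-1-ene (methyl trans to the silyloxy group)
Conditions: Me2CuLi (from MeLi, CuI), TMSCl, Et3N, THF, −78 °C
Reagents that add atoms: lithium dimethylcuprate, [Li+].C[Cu-]C; chlorotrimethylsilane, C[Si](C)(C)Cl
Why: Cuprate conjugate addition should occur anti to the C4 silyloxy group, and in situ O-silylation traps the enolate regiospecifically, which prevents proton transfer to the other α-carbon and E1cB loss of the silyloxy group. The new methyl-bearing centre is erased in step 2.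

Step 2
Reactants: 2 (3R,4R)-4-(tert-butyldimethylsilyloxy)-3-methyl-1-(trimethylsilyloxy)cyclopent-1-ene
Product: 3 (R)-4-(tert-butyldimethylsilyloxy)-3-methylcyclopent-2-en-1-one
Conditions: Pd(OAc)2 (10 mol %), O2 (1 atm), DMSO, rt
Reagents that add atoms: none
Why: Saegusa–Ito oxidation: divalent palladium adds to the enol ether α-carbon and β-hydride elimination from the methyl-bearing carbon regenerates the enone with the methyl on the β-carbon. The silyloxy stereocentre is not touched.

Step 3
Reactants: 4 dimethyl 3-methylpentanedioate
Product: 5 4-methyl-1,2-bis(trimethylsilyloxy)cyclopent-1-ene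
Conditions: Na, TMSCl, toluene, reflux
Reagents that add atoms: chlorotrimethylsilane, C[Si](C)(C)Cl
Why: Silyl acyloin condensation (Rühlmann variant): electron transfer from sodium couples the two ester carbons, and TMSCl traps the enediolate and the methoxide, which suppresses Dieckmann cyclisation. Five-membered ring formation is the favourable case.

Step 4
Reactants: 3 (R)-4-(tert-butyldimethylsilyloxy)-3-methylcyclopent-2-en-1-one; 5 4-methyl-1,2-bis(trimethylsilyloxy)cyclopent-1-ene
Product: 6 cis-anti-cis tricyclic C4 ketone (cyclobutane C1–C5–C6–C10 fused to ring A and, on its other face, to the 8α-methylcyclopentane ring; 1β-methyl, 5β-H, 2β-OTBS, 6α,10α-bis(trimethylsilyloxy))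
Conditions: hν (medium-pressure Hg lamp, Pyrex filter), 5 (4 equiv), hexane, −20 °C
Reagents that add atoms: none
Why: Enone–alkene [2+2] photocycloaddition through the enone triplet and a 1,4-diradical; both five-membered rings must be cis-fused to the cyclobutane and the usual anti arrangement of the two rings is expected. The alkene should add to the enone face opposite the adjacent silyloxy group, which sets C1 and C5 (methyl and H cis to OTBS), and the symmetric alkene leaves no regiochemical choice.

Step 5
Reactants: 6 cis-anti-cis tricyclic C4 ketone; 7 isopropylmagnesium chloride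
Product: 8 tricyclic carbinol (as 6, with 4α-hydroxy and 4β-isopropyl in place of the ketone)
Conditions: CeCl3 (anhydrous), iPrMgCl, THF, −78 °C; aq NH4Cl
Reagents that add atoms: isopropylmagnesium chloride (7), CC(C)[Mg]Cl
Why: Organocerium 1,2-addition: the weakly basic isopropylcerium reagent should add to the enolisable β-silyloxy ketone without enolisation, elimination or hydride transfer. Attack is expected on the convex β face because the cyclobutane and the C6 trimethylsilyloxy group lie under the carbonyl, which gives the 4α-hydroxy-4β-isopropyl centre.

Step 6
Reactants: 8 tricyclic carbinol bis(trimethylsilyl) ether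
Product: 9 tricyclic triol (cis-cyclobutane-6α,10α-diol, 4α-hydroxy-4β-isopropyl, 2β-OTBS, 1β-methyl, 5β-H, 8α-methyl)
Conditions: K2CO3, MeOH, 0 °C → rt
Reagents that add atoms: none
Why: Base-catalysed methanolysis removes the two labile trimethylsilyl ethers while the hindered secondary TBS ether stays. Because C4 is already a carbinol, the freed cyclobutanols have no β-carbonyl and cannot fragment by retro-aldol (de Mayo) opening.

Step 7
Reactants: 9 tricyclic triol
Product: 10 cis-fused bicyclo[5.3.0]decane-6,10-dione (1β-methyl, 5β-H, 2β-OTBS, 4α-hydroxy-4β-isopropyl, 8α-methyl)
Conditions: Pb(OAc)4, pyridine, CH2Cl2, −20 → 0 °C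
Reagents that add atoms: none
Why: Criegee glycol cleavage: the cis-diol displaces two acetates on tetravalent lead to form a five-membered cyclic lead diester, which fragments in a concerted two-electron step to the C6 and C10 ketones and divalent lead. The closest known reaction type is the Pb(OAc)4 or periodate cleavage of cyclobutane-1,2-diols derived from enone photoadducts of 1,2-bis(silyloxy)cycloalkenes. No ring is closed by bond formation: ring B appears because scission of the C6–C10 bond shared by the four-membered ring and the methylcyclopentane merges them into one seven-membered ring, and relief of cyclobutane strain drives the fragmentation. No stereocentre is created; C1, C2, C4 and C5 take no part and keep the configurations set in steps 4 and 5, so the cis ring fusion is inherited from the photoadduct. The selectivity needed is chemoselectivity for the 1,2-diol over the isolated C4 tertiary alcohol, secured because only the vicinal hydroxyls, held nearly eclipsed by the cyclobutane, can form the cyclic diester. Low temperature, pyridine buffering and immediate use of 10 are specified because the product is a β-hydroxy ketone with an epimerisable C5–H.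

Step 8
Reactants: 10 cis-fused bicyclo[5.3.0]decane-6,10-dione
Product: 11 6β-hydroxy-10-ketone (4α,6β-diol, otherwise as 10)
Conditions: Me4NBH(OAc)3, AcOH/MeCN, −30 → 0 °C
Reagents that add atoms: none
Why: Saksena–Evans hydroxyl-directed reduction: the C4 hydroxyl exchanges onto boron and hydride is delivered through a six-membered transition state, which geometry allows only on the concave α face of C6 where O4 lies, so the 6β-alcohol should result. The C10 ketone has no β-hydroxyl and is flanked by the quaternary C1, so this mild reagent should leave it alone.

Step 9
Reactants: 11 6β-hydroxy-10-ketone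
Product: 12 4α,6β-O-isopropylidene acetal (acetonide) of 11
Conditions: 2-methoxypropene, PPTS (cat.), CH2Cl2, 0 °C → rt
Reagents that add atoms: 2-methoxypropene, COC(C)=C
Why: Acid-catalysed acetonide formation across the 1,3-diol; O4 and O6 can reach a six-membered dioxane that is cis-fused to ring A. It masks both hydroxyls for the enolate chemistry, ties ring B into one conformation and draws any C6–O/C10 hemiketal back to the open form.

Step 10
Reactants: 12 acetonide 10-ketone
Product: 13 acetonide C9=C10 trimethylsilyl enol ether
Conditions: LDA, THF, −78 °C; TMSCl, Et3N, −78 → 0 °C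
Reagents that add atoms: chlorotrimethylsilane, C[Si](C)(C)Cl
Why: Kinetic enolisation and O-silylation; C1 is quaternary, so deprotonation is possible only at C9 and one regioisomer must form. An amide base is chosen over a silyl triflate because silyl triflates open acetonides.

Step 11
Reactants: 13 acetonide C9=C10 trimethylsilyl enol ether
Product: 14 acetonide C8=C9 enone (8-methyl, C10 ketone)
Conditions: Pd(OAc)2 (1.1 equiv), MeCN, rt
Reagents that add atoms: none
Why: Saegusa–Ito oxidation: palladation at C9 and syn β-hydride elimination of the single C8 hydrogen should give the C8=C9 enone. The C8 stereocentre disappears, so both C8 epimers converge here.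

Step 12
Reactants: 14 acetonide C8=C9 enone
Product: 15 acetonide 10α-allylic alcohol
Conditions: NaBH4, CeCl3·7H2O, MeOH, −78 → −40 °C
Reagents that add atoms: none
Why: Luche reduction should give 1,2-reduction only. Hydride is expected on the convex β face of the cis-fused bicycle, anti to the C1–C2 bond (Felkin–Anh arrangement), because ring A and the dioxane screen the concave face, so the new hydroxyl should be α.

Step 13
Reactants: 15 acetonide 10α-allylic alcohol
Product: 16 2β-(tert-butyldimethylsilyloxy)dauc-8-ene-4α,6β,10α-triol (5β-H)
Conditions: PPTS, MeOH, rt
Reagents that add atoms: none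
Why: Acid-catalysed transketalisation to methanol; the acetonide, strained by its tertiary oxygen, should be cleaved under conditions mild enough for the allylic alcohol and the neopentylic TBS ether.

Step 14
Reactants: 16 2β-(tert-butyldimethylsilyloxy)dauc-8-ene-4α,6β,10α-triol; 17 angelic acid ((Z)-2-methylbut-2-enoic acid)
Product: 19 6β,10α-bis(angeloyloxy)-2β-(tert-butyldimethylsilyloxy)dauc-8-en-4α-ol, via angelic 2,4,6-trichlorobenzoic anhydride 18 (not isolated)
Conditions: 17, 2,4,6-trichlorobenzoyl chloride, Et3N, toluene, rt; then 16, 80 °C
Reagents that add atoms: angelic acid (17), C/C=C(/C)C(=O)O; 2,4,6-trichlorobenzoyl chloride, O=C(Cl)c1c(Cl)cc(Cl)cc1Cl (its aroyl group is carried only by intermediate 18)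
Why: Yamaguchi-type esterification run without DMAP: the alcohols attack the less hindered angeloyl carbonyl of the mixed anhydride, and the absence of a nucleophilic catalyst avoids addition–elimination isomerisation of the (Z)-ester to the tiglate. The two secondary hydroxyls should react while the tertiary C4 hydroxyl is too hindered.

Step 15
Reactants: 19 6β,10α-bis(angeloyloxy)-2β-(tert-butyldimethylsilyloxy)dauc-8-en-4α-ol
Product: 20 6β,10α-bis(angeloyloxy)dauc-8-ene-2β,4α-diol (5β-H; 1R,2R,4S,5R,6R,10R), the target
Conditions: HF·pyridine, pyridine, THF, 0 °C → rt
Reagents that add atoms: none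
Why: Fluoride-mediated desilylation under buffered, mildly acidic conditions should cleave the TBS ether without ester migration, hydrolysis or Z-to-E isomerisation.

## Compound list

1 | (R)-4-(tert-butyldimethylsilyloxy)cyclopent-2-en-1-one | O=C1C=C[C@H](O[Si](C)(C)C(C)(C)C)C1 | starting material
2 | (3R,4R)-4-(tert-butyldimethylsilyloxy)-3-methyl-1-(trimethylsilyloxy)cyclopent-1-ene | C[Si](C)(C)OC1=C[C@@H](C)[C@H](O[Si](C)(C)C(C)(C)C)C1 | intermediate
3 | (R)-4-(tert-butyldimethylsilyloxy)-3-methylcyclopent-2-en-1-one | O=C1C=C(C)[C@H](O[Si](C)(C)C(C)(C)C)C1 | intermediate
4 | dimethyl 3-methylpentanedioate | COC(=O)CC(C)CC(=O)OC | starting material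
5 | 4-methyl-1,2-bis(trimethylsilyloxy)cyclopent-1-ene | C[Si](C)(C)OC1=C(O[Si](C)(C)C)CC(C)C1 | intermediate
6 | cis-anti-cis tricyclic C4 ketone (photoadduct; 2β-OTBS, 6α,10α-bis-OTMS) | C[Si](C)(C)O[C@]13C[C@@H](C)C[C@]3(O[Si](C)(C)C)[C@@]2(C)[C@H](O[Si](C)(C)C(C)(C)C)CC(=O)[C@@H]12 | intermediate
7 | isopropylmagnesium chloride | CC(C)[Mg]Cl | starting material
8 | tricyclic carbinol (4α-hydroxy-4β-isopropyl, 6α,10α-bis-OTMS, 2β-OTBS) | C[Si](C)(C)O[C@]13C[C@@H](C)C[C@]3(O[Si](C)(C)C)[C@@]2(C)[C@H](O[Si](C)(C)C(C)(C)C)C[C@](O)(C(C)C)[C@@H]12 | intermediate
9 | tricyclic triol (cis-cyclobutane-6,10-diol, 4α-hydroxy-4β-isopropyl, 2β-OTBS) | O[C@]13C[C@@H](C)C[C@]3(O)[C@@]2(C)[C@H](O[Si](C)(C)C(C)(C)C)C[C@](O)(C(C)C)[C@@H]12 | intermediate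
10 | cis-fused bicyclo[5.3.0]decane-6,10-dione (4α-hydroxy-4β-isopropyl, 2β-OTBS) | O=C1C[C@@H](C)CC(=O)[C@@]2(C)[C@H](O[Si](C)(C)C(C)(C)C)C[C@](O)(C(C)C)[C@@H]12 | intermediate
11 | 6β-hydroxy-10-ketone (4α,6β-diol) | O[C@@H]1C[C@@H](C)CC(=O)[C@@]2(C)[C@H](O[Si](C)(C)C(C)(C)C)C[C@](O)(C(C)C)[C@@H]12 | intermediate
12 | 4α,6β-O-isopropylidene 10-ketone | CC1(C)O[C@@H]2C[C@@H](C)CC(=O)[C@@]3(C)[C@H](O[Si](C)(C)C(C)(C)C)C[C@](O1)(C(C)C)[C@@H]23 | intermediate
13 | acetonide C9=C10 trimethylsilyl enol ether | CC1(C)O[C@@H]2C[C@@H](C)C=C(O[Si](C)(C)C)[C@@]3(C)[C@H](O[Si](C)(C)C(C)(C)C)C[C@](O1)(C(C)C)[C@@H]23 | intermediate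
14 | acetonide C8=C9 enone | CC1(C)O[C@@H]2CC(C)=CC(=O)[C@@]3(C)[C@H](O[Si](C)(C)C(C)(C)C)C[C@](O1)(C(C)C)[C@@H]23 | intermediate
15 | acetonide 10α-allylic alcohol | CC1(C)O[C@@H]2CC(C)=C[C@@H](O)[C@@]3(C)[C@H](O[Si](C)(C)C(C)(C)C)C[C@](O1)(C(C)C)[C@@H]23 | intermediate
16 | 2β-(tert-butyldimethylsilyloxy)dauc-8-ene-4α,6β,10α-triol | O[C@@H]1CC(C)=C[C@@H](O)[C@@]2(C)[C@H](O[Si](C)(C)C(C)(C)C)C[C@](O)(C(C)C)[C@@H]12 | intermediate
17 | angelic acid | C/C=C(/C)C(=O)O | starting material
18 | angelic 2,4,6-trichlorobenzoic anhydride | C/C=C(/C)C(=O)OC(=O)c1c(Cl)cc(Cl)cc1Cl | intermediate
19 | 6β,10α-bis(angeloyloxy)-2β-(tert-butyldimethylsilyloxy)dauc-8-en-4α-ol | C/C=C(/C)C(=O)O[C@@H]1CC(C)=C[C@@H](OC(=O)/C(C)=C\C)[C@@]2(C)[C@H](O[Si](C)(C)C(C)(C)C)C[C@](O)(C(C)C)[C@@H]12 | intermediate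
20 | 6β,10α-bis(angeloyloxy)dauc-8-ene-2β,4α-diol (CNP0249167.1) | C/C=C(/C)C(=O)O[C@@H]1CC(C)=C[C@@H](OC(=O)/C(C)=C\C)[C@@]2(C)[C@H](O)C[C@](O)(C(C)C)[C@@H]12 | target

## Step count and least certain steps

Total: 15 steps. Longest linear sequence: 14 steps (1 to 20 through steps 1, 2 and 4–15); step 3 is a one-step side branch.

Step 7 (key step). The cleavage itself is expected to be fast. What may go wrong is decay of the product during isolation: retro-aldol opening of ring A across C4–C5, epimerisation of C5 or dehydration, all driven by the β-hydroxy ketone. The fallback sets out from 9 and comes back at 11. Cleavage and directed reduction are joined in one flask (Pb(OAc)4, 1.0 equiv, in AcOH/MeCN at 0 °C, then Me4NBH(OAc)3 at −30 °C), so that the dione is reduced as soon as it forms and is never concentrated or chromatographed. This makes no compound outside the list (F0).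

Step 12. Poor facial selectivity is the main risk: the C10 carbonyl is flanked by the C1 methyl on the convex face and by C2 on the concave face, and ring B is flexible, so hydride delivery from the α face could compete and give the 10β-alcohol. The fallback sets out from 14 and comes back at 15. It replaces substrate control by reagent control: Corey–Bakshi–Shibata reduction with (S)-2-methyl-CBS-oxazaborolidine and catecholborane in toluene at −78 °C. The model with the quaternary C1 flank as the large group points to the (S) catalyst for the 10R alcohol; the (R) catalyst is the choice should the alkene flank dominate. No compound outside the list is made (F0).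

Step 8. Slow ligand exchange of the hindered tertiary C4 hydroxyl on boron may leave the dione exposed to acid long enough for retro-aldol or dehydration to compete with reduction. The fallback sets out from 10 and comes back at 11. The directing group is tied on covalently first: Me2SiHCl, Et3N and DMAP give the C4 dimethylsilyl ether F1. SnCl4 in CH2Cl2 at −78 °C then promotes intramolecular hydrosilylation of the C6 ketone from the same α face to give the cyclic dimethylsilylene F2. K2CO3 in MeOH releases 11.

Step 14. Incomplete acylation of the neopentylic allylic C10 hydroxyl under catalyst-free conditions, or Z-to-E isomerisation once forcing conditions or nucleophilic catalysts are used, are the likely failures. The fallback sets out from 16 and comes back at 19. The (Z)-alkene is built after the ester bonds: esterification with 2-[bis(2,2,2-trifluoroethoxy)phosphoryl]propanoic acid (EDC·HCl, DMAP) gives the bis(phosphonopropionate) F3, an epimer mixture at the two phosphonate α-carbons. Still–Gennari olefination (KHMDS, 18-crown-6, THF, −78 °C, acetaldehyde) then forms both (Z)-2-methylbut-2-enoates.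

Step 5. Hydride transfer from the isopropyl reagent to the hindered carbonyl, or enolisation toward C3 followed by loss of the C2 silyloxy group, may compete with addition. The fallback sets out from 6 and comes back at 8. A smaller sp2 nucleophile without a transferable β-hydrogen is used: isopropenylmagnesium bromide with CeCl3 in THF at −78 °C gives the isopropenyl carbinol F4, and hydrogenation (H2, PtO2, EtOAc) of its 1,1-disubstituted alkene gives 8.

## Further compounds

F0 | step 7 | none | none
F0 | step 12 | none | none
F1 | step 8 | C4 dimethylsilyl ether of dione 10 | O=C1C[C@@H](C)CC(=O)[C@@]2(C)[C@H](O[Si](C)(C)C(C)(C)C)C[C@](O[SiH](C)C)(C(C)C)[C@@H]12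
F2 | step 8 | 4α,6β-O-dimethylsilylene 10-ketone | C[Si]1(C)O[C@@H]2C[C@@H](C)CC(=O)[C@@]3(C)[C@H](O[Si](C)(C)C(C)(C)C)C[C@](O1)(C(C)C)[C@@H]23
F3 | step 14 | 6β,10α-bis{2-[bis(2,2,2-trifluoroethoxy)phosphoryl]propanoyloxy}-2β-(tert-butyldimethylsilyloxy)dauc-8-en-4α-ol | CC(C(=O)O[C@@H]1CC(C)=C[C@@H](OC(=O)C(C)P(=O)(OCC(F)(F)F)OCC(F)(F)F)[C@@]2(C)[C@H](O[Si](C)(C)C(C)(C)C)C[C@](O)(C(C)C)[C@@H]12)P(=O)(OCC(F)(F)F)OCC(F)(F)F
F4 | step 5 | tricyclic isopropenyl carbinol (4α-hydroxy-4β-isopropenyl analogue of 8) | C[Si](C)(C)O[C@]13C[C@@H](C)C[C@]3(O[Si](C)(C)C)[C@@]2(C)[C@H](O[Si](C)(C)C(C)(C)C)C[C@](O)(C(C)=C)[C@@H]12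
A1 | alternative 1 | cis-fused hydroazulen-6-one with C8=C9, 10α-(4-methoxybenzyloxy), 2β-OTBS and 4β-triethylsilyloxy | O=C1CC(C)=C[C@@H](OCc3ccc(OC)cc3)[C@@]2(C)[C@H](O[Si](C)(C)C(C)(C)C)C[C@H](O[Si](CC)(CC)CC)[C@@H]12
A2 | alternative 2 | dimethyl cyclopentane-cis-1,2-dicarboxylate (C10 and C6 esters on C1 and C5; 1β-methyl, 2β-OTBS, 4α-triethylsilyloxy-4β-isopropyl) | COC(=O)[C@@H]1[C@@](O[Si](CC)(CC)CC)(C(C)C)C[C@@H](O[Si](C)(C)C(C)(C)C)[C@]1(C)C(=O)OC
A3 | alternative 3 | bicyclic cycloheptadiene (C5=C6 TBS enol ether, C8 methyl ester on C8=C9, 10α-OTBS, 2β-triisopropylsilyloxy, 4β-isopropyl) | CC(C)(C)[Si](C)(C)OC=1CC(C(=O)OC)=C[C@@H](O[Si](C)(C)C(C)(C)C)[C@@]2(C)[C@H](O[Si](C(C)C)(C(C)C)C(C)C)C[C@H](C(C)C)C=12
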